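## Analysis of the target

Target 27 consists of two 7-methoxycoumarins joined through a 3,6-dimethylcyclohex-2-ene. With the carbocycle numbered C1 to C6, C1 is a methine that carries position 6 of coumarin A, and C2=C3 is a trisubstituted alkene with the methyl on C3. C4 and C5 are methylenes, and C6 is a quaternary carbon bearing a methyl group and the (E)-vinyl unit Ca=Cb, which ends at position 8 of coumarin B. There are two stereocentres, C1 (R) and C6 (R); they are vicinal, and the aryl group on C1 is cis to Ca and trans to the C6 methyl. The sensitive groups are the two coumarin lactones (hydride, hydroxide, strong nucleophiles), the C2=C3 alkene (acid can move it to C3=C4), the benzylic and allylic C1–H bond, and the methoxystyrene (strong acid, light). The difficulty is to set an aryl-bearing tertiary centre next to an all-carbon quaternary centre in the right relative and absolute sense while keeping the ring alkene at C2=C3. A second difficulty is to join two coumarins of different substitution pattern (6-alkyl and 8-alkenyl). The strategy rests on one feature: the oxygen on position 7 of coumarin A is ortho to the aryl–C1 bond, and Ca is cis to that aryl group. That oxygen, the two arene carbons, C1, C6 and Ca can therefore be drawn as a six-membered lactone in which Ca is a carbonyl carbon, and this ester is the tether that delivers the arene to C1.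

## Retrosynthetic reasoning

**Ca=Cb alkene.** The styrene bond of 27 is cut last, giving core aldehyde 20 and the 1-phenyltetrazolyl sulfone 26. It is the only bond that separates the two coumarins into pieces of comparable size. The aldehyde carbon of 20 sits on a quaternary carbon, so it cannot enolise or epimerise. The opposite polarity would need a sulfone on a neopentyl carbon, which is hard to make. The forward reaction must give the E alkene without touching either lactone.

**Sulfone 26.** The C–S bond and then the C8–carbon bond are cut back to umbelliferone 21 by way of sulfide 25, alcohol 24, aldehyde 23 and hydroxy aldehyde 22. The 7-hydroxyl of 21 directs a one-carbon electrophile to C8, so the 7,8-pattern of coumarin B comes from the cheapest coumarin.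

**Pyranone ring of coumarin A.** In 20 (through alcohol 19 and acetate 18) the C3=C4 bond and the lactone C–O bond are cut, leading to salicylaldehyde 16. Its formyl group and free phenol go back to aryl aldehyde 15 and then to the 2,4-dimethoxyarene 14. This works because the only arene position that is para to one methoxy group, ortho to the other and not flanked by two substituents is the future C4a. The methoxy group next to the new aldehyde can be cleaved selectively by chelation. Building coumarin A late keeps its lactone away from the hydride used earlier.

**Revealing the tether.** Acetate 14 comes from alcohol 13, and 13 from diol 12 by methylation of the phenol. Diol 12 is the reduction product of lactone 11. In 11 the phenol oxygen (the future 7-methoxy oxygen) and Ca are joined as an aryl ester. One hydride reduction therefore frees both handles. The cost is that the methoxy group present in 11 must later become the ring oxygen of coumarin A, which the formylation and demethylation sequence achieves.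

**Aryl–C1 bond (key disconnection).** In 11 the bond between C1 and the arene is cut, giving the tertiary allylic alcohol 10. It is cut here because ionising 10 gives an allyl cation over C1, C2 and C3, and the ester can bring the arene only to C1. The forward step therefore makes the hindered aryl–C1 bond, fixes the cis relation to Ca and leaves the alkene at C2=C3. No other single bond gains as much.

**Allylic alcohol 10.** The C3–O bond and the C1=C2 alkene of 10 go back, through hydroxy selenide 8, to the C2=C3 alkene of ester 7. The alkene of 7 is already where 27 needs it. It is moved to C1=C2 with oxidation at C3 only to activate C1, and it returns in the key step. Either carbinol epimer serves.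

**Ester and carbocycle.** The ester C–O bond of 7 is cut to acid 4 and 3-methoxyphenol 5. Acid 4 comes from aldehyde 3. Two ring bonds of 3 are cut in a Diels–Alder sense to isoprene 1 and methacrolein 2. This makes the six-membered ring and the quaternary stereocentre in one catalytic step from two bulk chemicals, and the forward reaction must control only one face of 2.

## Alternatives that were turned down

**Alternative 1: aryne insertion to build ring B.**
- Disconnection: the aryl–Cb bond and the aryl–oxygen bond of ring B are cut. Ring B is traced to an aryne, and the C6–Ca–Cb unit to the one-carbon-homologated core acid A2.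
- Forward key step: the aryne released from silyl triflate A3 with CsF is attacked by the carboxylate oxygen at the carbon meta to methoxy. The aryl anion formed ortho to methoxy attacks the acyl carbon, and collapse of the four-membered intermediate gives the 2-hydroxy-6-methoxyphenyl ketone A1.
- For: it sets the oxygen, carbon and methoxy substituents of ring B contiguously with regiochemistry dictated by the aryne polarisation. On this point it is stronger than the chosen route, where the ortho-formylation of 21 has to find C8.
- Against: A2 already contains both stereocentres and coumarin A, so none of the core problems is addressed. A2 needs a homologation at a neopentyl position. After the insertion, ring B still needs a formylation and a lactonisation, and the ketone must be reduced and dehydrated to the E-styrene next to an acid-sensitive alkene. Protonation of the aryl anion competes with acyl transfer for a free acid.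
- Comparison: five or six operations replace one olefination. The chosen route offers instead a convergent last step with a separately made coumarin B, and spends its invention on the core.

**Alternative 2: organocatalytic Michael–Henry annulation.**
- Disconnection: C1–C6 and C2–C3 of the carbocycle are cut, giving keto aldehyde A5 and nitrostyrene A6.
- Forward key step: a chiral primary amine–thiourea adds the enamine of the branched aldehyde of A5 to A6. An amine base then closes the nitronate onto the methyl ketone to give nitro alcohol A4.
- For: ring and both stereocentres come from acyclic materials in one catalytic operation, and the aryl–C1 bond is already in A6. On both points it is stronger than the chosen route, which sets one centre by catalyst and relays the other.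
- Against: enamines of α,α-disubstituted aldehydes are sluggish. The primary amine also condenses with the methyl ketone, and A5 is a 1,5-dicarbonyl compound prone to intramolecular aldol condensation. The syn or anti sense between the quaternary and the aryl-bearing centre is not secured by anything in the substrate. Above all, the nitro group on C2 and the hydroxyl on C3 must be turned into the C2=C3 alkene. Dehydration gives a nitroalkene, and denitration followed by dehydration leaves C2=C3, C3=C4 and exocyclic alkenes open.
- Comparison: the chosen route answers exactly this regiochemical question through the allyl cation, and the cis relation through geometry, at the price of a stoichiometric tether.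

**Alternative 3: conjunctive coupling on a dienyl boronate.**
- Disconnection: the C1–aryl and C6–methyl bonds are cut across a C1=C6 double bond, giving dienyl boronate A8, aryl triflate A9 and a methyl nucleophile.
- Forward key step: the methyl–boron ate complex of A8 reacts with A9 under Pd(OAc)2 and a MandyPhos ligand. Methyl migrates from boron to C6 while the aryl group is delivered to C1 on the opposite face, giving tertiary boronate A7 with boron cis to the aryl group.
- For: two C–C bonds and both stereocentres form in one enantioselective step with the correct relative configuration, and boron is a stereoretentive handle. In step economy to the core it is stronger than the chosen route.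
- Against: this coupling is established for simple acyclic alkenyl boronates. Here the alkenyl boronate is cyclic, β-substituted and part of a conjugated diene, so palladium can enter allyl-type 1,4-pathways, and the migration must create a quaternary ring carbon. The tertiary boronate then has to be turned into the E-styryl group at a congested centre. The direct boron-to-alkene olefination would need an alkenyllithium of coumarin B, which its lactone does not allow, so several further steps follow.
- Comparison: the chosen route is longer to the core, but every step before the key step is standard, and the stereochemical outcome of the key step is enforced by ring geometry and not by a ligand on an untested substrate class.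

Key step: step 6

## Route

Assumption: the (S)-configured oxazaborolidinium ion of step 1 is taken to deliver isoprene to the Re face of the α-carbon of methacrolein, as the formyl C–H···O binding model predicts for 2-substituted acroleins. If the sense proved opposite, the (R)-catalyst would be used with no other change.

Step 1
Reactants: 1 isoprene; 2 methacrolein
Product: 3 (S)-1,4-dimethylcyclohex-3-ene-1-carbaldehyde
Conditions: 1 (5 equiv), (S)-1-(2-methylphenyl)-3,3-diphenyltetrahydro-1H,3H-pyrrolo[1,2-c][1,3,2]oxazaborole (10 mol%) + Tf2NH (8 mol%), CH2Cl2, −78 °C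
Reagents that add atoms: none
Why: Lewis-acid-catalysed enantioselective Diels–Alder reaction; the protonated oxazaborolidine binds the s-trans enal, lowers its LUMO and shields one face, isoprene adds with para orientation (its C1 to the β-carbon), and the catalyst alone sets the quaternary centre, Re-face attack at the α-carbon giving the (S)-aldehyde.

Step 2
Reactants: 3 (S)-1,4-dimethylcyclohex-3-ene-1-carbaldehyde
Product: 4 (S)-1,4-dimethylcyclohex-3-ene-1-carboxylic acid
Conditions: NaClO2, NaH2PO4, 2-methyl-2-butene, t-BuOH/H2O, 0 °C → rt
Reagents that add atoms: sodium chlorite, [Na+].[O-]Cl=O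
Why: Pinnick oxidation; chlorous acid oxidises the non-enolisable aldehyde under buffered conditions that cannot affect the quaternary centre, and 2-methyl-2-butene traps the hypochlorous acid that would otherwise attack the ring alkene.

Step 3
Reactants: 4 (S)-1,4-dimethylcyclohex-3-ene-1-carboxylic acid; 5 3-methoxyphenol
Product: 7 3-methoxyphenyl (S)-1,4-dimethylcyclohex-3-ene-1-carboxylate, via acid chloride 6 (not isolated)
Conditions: (COCl)2, DMF (cat.), CH2Cl2, 0 °C → rt; then 5, Et3N, DMAP (cat.), CH2Cl2, 0 °C → rt
Reagents that add atoms: oxalyl chloride, ClC(=O)C(=O)Cl (supplies the chlorine of intermediate 6; no reagent atom remains in 7)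
Why: acyl chloride formation followed by DMAP-catalysed acylation of a phenol; the acid chloride overcomes the pivalate-like hindrance of the acid, and the same hindrance makes the aryl ester robust in the steps that follow.

Step 4
Reactants: 7 3-methoxyphenyl (S)-1,4-dimethylcyclohex-3-ene-1-carboxylate
Product: 8 3-methoxyphenyl (1S)-4-hydroxy-1,4-dimethyl-3-(phenylselanyl)cyclohexane-1-carboxylate (3,4-trans hydroxy selenide as a mixture of two diastereomers)
Conditions: PhSeCl, MeCN/H2O (5:1), rt
Reagents that add atoms: benzeneselenenyl chloride, Cl[Se]c1ccccc1; water, O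
Why: electrophilic hydroxyselenation; the seleniranium ion on the trisubstituted alkene is opened anti by water at the tertiary carbon (Markovnikov), which puts selenium on the secondary carbon and oxygen on the methyl-bearing carbon under mildly acidic conditions that the aryl ester tolerates, and the configuration of the two new centres does not matter because one is eliminated in step 5 and the other ionised in step 6.

Step 5
Reactants: 8 3-methoxyphenyl (1S)-4-hydroxy-1,4-dimethyl-3-(phenylselanyl)cyclohexane-1-carboxylate
Product: 10 3-methoxyphenyl (1S)-4-hydroxy-1,4-dimethylcyclohex-2-ene-1-carboxylate (both C4 epimers), via selenoxide 9 (not isolated)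
Conditions: 30% H2O2, pyridine, THF, 0 °C → rt
Reagents that add atoms: hydrogen peroxide, OO (supplies the selenoxide oxygen of intermediate 9; no reagent atom remains in 10)
Why: selenoxide syn-elimination; the carbinol carbon bears no hydrogen, so PhSeOH can be lost only towards the methylene next to the quaternary carbon, which gives the transposed tertiary allylic alcohol, and pyridine buffers the seleninic acid and suppresses epoxidation by perseleninic acid.

Step 6
Reactants: 10 3-methoxyphenyl (1S)-4-hydroxy-1,4-dimethylcyclohex-2-ene-1-carboxylate
Product: 11 (6aS,10aS)-3-methoxy-6a,9-dimethyl-6a,7,8,10a-tetrahydro-6H-benzo[c]chromen-6-one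
Conditions: BF3·OEt2 (1.1 equiv), 4 Å MS, CH2Cl2 (0.01 M), −40 → 0 °C; aq. NaHCO3
Reagents that add atoms: none
Why: BF3 complexes and ionises the tertiary hydroxyl, so both carbinol epimers of 10 converge on one cyclohexenyl cation delocalised over C1, C2 and C3. The arene carbon ortho to the ester oxygen and para to methoxy attacks the secondary terminus C1 and rearomatises by proton loss, which leaves the double bond at C2=C3 (intramolecular Friedel–Crafts allylation). The closest known reactions are the Lewis-acid coupling of menthadienol-type tertiary allylic alcohols with resorcinol ethers and the acid-mediated closure of aryl 3-methylbut-2-enoates to 4,4-dimethyl-3,4-dihydrocoumarins, which uses the same ester tether and ring size. The six-membered lactone ring is closed by C–C bond formation in a 6-exo-trig mode with respect to the allyl cation (C1 inside and C2 outside the new ring), the arene double bond being endocyclic. The new stereocentre C10a (C1 of the carbocycle) is controlled by the existing quaternary centre C6a: the arene must approach C1 perpendicular to the allyl plane, and a three-atom tether anchored on the neighbouring carbon reaches only the face that carries the carbonyl carbon, so the ring fusion is cis. The step needs regioselectivity on the cation, which the tether secures because attack at C3 would require a bridged ring, and on the arene, which the para methoxy group secures by making that carbon more nucleophilic and less hindered than the one between the two oxygens. High dilution suppresses intermolecular alkylation, and low temperature with a prompt quench keeps the product alkene from migrating to C3=C4.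

Step 7
Reactants: 11 (6aS,10aS)-3-methoxy-6a,9-dimethyl-6a,7,8,10a-tetrahydro-6H-benzo[c]chromen-6-one
Product: 12 2-[(1R,6S)-6-(hydroxymethyl)-3,6-dimethylcyclohex-2-en-1-yl]-5-methoxyphenol
Conditions: LiAlH4, THF, 0 °C → rt; aq. KNaC4H4O6 (potassium sodium tartrate) work-up
Reagents that add atoms: none
Why: hydride reduction of an aryl ester (lactone) releases the phenol and the neopentyl primary alcohol in one operation; neither stereocentre can enolise, the isolated alkene is inert to hydride, and the neutral work-up avoids acid-promoted addition of the phenol to the ring alkene.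

Step 8
Reactants: 12 2-[(1R,6S)-6-(hydroxymethyl)-3,6-dimethylcyclohex-2-en-1-yl]-5-methoxyphenol
Product: 13 [(1S,2R)-2-(2,4-dimethoxyphenyl)-1,4-dimethylcyclohex-3-en-1-yl]methanol
Conditions: MeI, K2CO3, acetone, reflux
Reagents that add atoms: iodomethane, CI
Why: Williamson ether synthesis; carbonate deprotonates only the phenol, so methylation is selective for the aryl oxygen over the neopentyl alcohol, and this oxygen becomes the 7-methoxy group of coumarin A.

Step 9
Reactants: 13 [(1S,2R)-2-(2,4-dimethoxyphenyl)-1,4-dimethylcyclohex-3-en-1-yl]methanol
Product: 14 [(1S,2R)-2-(2,4-dimethoxyphenyl)-1,4-dimethylcyclohex-3-en-1-yl]methyl acetate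
Conditions: Ac2O, pyridine, DMAP (cat.), CH2Cl2, rt
Reagents that add atoms: acetic anhydride, CC(=O)OC(C)=O
Why: DMAP-catalysed acetylation of the primary alcohol; an acetate is chosen because it survives the chloroiminium reagent, BCl3 at low temperature and hot amine solvent, where a silyl ether would not.

Step 10
Reactants: 14 [(1S,2R)-2-(2,4-dimethoxyphenyl)-1,4-dimethylcyclohex-3-en-1-yl]methyl acetate
Product: 15 [(1S,2R)-2-(5-formyl-2,4-dimethoxyphenyl)-1,4-dimethylcyclohex-3-en-1-yl]methyl acetate
Conditions: POCl3, DMF, 0 → 60 °C; then aq. NaOAc
Reagents that add atoms: N,N-dimethylformamide, CN(C)C=O; water, O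
Why: Vilsmeier–Haack formylation; the chloroiminium ion attacks the one arene position that is para to one methoxy group, ortho to the other and not flanked by two substituents (the future C4a of coumarin A), and the dialkoxyarene is far more nucleophilic towards this weak electrophile than the trisubstituted alkene.

Step 11
Reactants: 15 [(1S,2R)-2-(5-formyl-2,4-dimethoxyphenyl)-1,4-dimethylcyclohex-3-en-1-yl]methyl acetate
Product: 16 [(1S,2R)-2-(5-formyl-4-hydroxy-2-methoxyphenyl)-1,4-dimethylcyclohex-3-en-1-yl]methyl acetate
Conditions: BCl3, CH2Cl2, −78 → 0 °C; aq. NaHCO3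
Reagents that add atoms: none
Why: chelation-controlled aryl methyl ether cleavage; BCl3 bridges the aldehyde oxygen and the ortho methoxy oxygen in a six-membered chelate and cleaves only that ether (as MeCl, so no HCl forms before the quench), leaving the methoxy group para to the aldehyde, the acetate and the alkene intact.

Step 12
Reactants: 16 [(1S,2R)-2-(5-formyl-4-hydroxy-2-methoxyphenyl)-1,4-dimethylcyclohex-3-en-1-yl]methyl acetate
Product: 18 [(1S,2R)-2-(7-methoxy-2-oxo-2H-chromen-6-yl)-1,4-dimethylcyclohex-3-en-1-yl]methyl acetate, via ethyl 2-hydroxycinnamate 17 (not isolated)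
Conditions: Ph3P=CHCO2Et, PhNEt2, reflux (about 215 °C)
Reagents that add atoms: ethyl (triphenylphosphoranylidene)acetate, CCOC(=O)C=P(c1ccccc1)(c1ccccc1)c1ccccc1
Why: Wittig olefination followed by thermal lactonisation; the stabilised ylide converts the salicylaldehyde into the 2-hydroxycinnamate, and at the boiling point of the amine solvent the E isomer equilibrates with the Z isomer, which closes to the coumarin with loss of ethanol.

Step 13
Reactants: 18 [(1S,2R)-2-(7-methoxy-2-oxo-2H-chromen-6-yl)-1,4-dimethylcyclohex-3-en-1-yl]methyl acetate
Product: 19 6-[(1R,6S)-6-(hydroxymethyl)-3,6-dimethylcyclohex-2-en-1-yl]-7-methoxy-2H-chromen-2-one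
Conditions: K2CO3, MeOH, rt; then 1 M HCl to pH 3
Reagents that add atoms: none
Why: base-catalysed transesterification removes the acetate; any coumarin opened by methoxide is the Z-configured hydroxycinnamate and recloses on the acidic work-up.

Step 14
Reactants: 19 6-[(1R,6S)-6-(hydroxymethyl)-3,6-dimethylcyclohex-2-en-1-yl]-7-methoxy-2H-chromen-2-one
Product: 20 (1S,2S)-2-(7-methoxy-2-oxo-2H-chromen-6-yl)-1,4-dimethylcyclohex-3-ene-1-carbaldehyde
Conditions: Dess–Martin periodinane, NaHCO3, CH2Cl2, 0 °C → rt
Reagents that add atoms: none
Why: Dess–Martin oxidation of the primary alcohol under buffered, non-aqueous conditions; the aldehyde has a quaternary α-carbon and therefore cannot epimerise.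

Step 15
Reactants: 21 umbelliferone (7-hydroxy-2H-chromen-2-one)
Product: 22 7-hydroxy-2-oxo-2H-chromene-8-carbaldehyde
Conditions: (CH2)6N4, CF3CO2H, reflux; then H2O, 60 °C
Reagents that add atoms: hexamethylenetetramine, C1N2CN3CN1CN(C2)C3; water, O
Why: Duff reaction; the iminium ion from hexamethylenetetramine substitutes the phenol ortho to the hydroxyl at C8, the usual site of ortho-formylation in 7-hydroxycoumarins, and hydrolysis of the benzylic imine gives the aldehyde.

Step 16
Reactants: 22 7-hydroxy-2-oxo-2H-chromene-8-carbaldehyde
Product: 23 7-methoxy-2-oxo-2H-chromene-8-carbaldehyde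
Conditions: MeI, K2CO3, DMF, rt
Reagents that add atoms: iodomethane, CI
Why: Williamson methylation of the phenol; the polar aprotic solvent compensates for the intramolecular hydrogen bond to the aldehyde.

Step 17
Reactants: 23 7-methoxy-2-oxo-2H-chromene-8-carbaldehyde
Product: 24 8-(hydroxymethyl)-7-methoxy-2H-chromen-2-one
Conditions: NaBH4, THF/MeOH, 0 °C
Reagents that add atoms: none
Why: borohydride reduction; the aryl aldehyde is reduced much faster at 0 °C than the conjugated lactone of the coumarin.

Step 18
Reactants: 24 8-(hydroxymethyl)-7-methoxy-2H-chromen-2-one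
Product: 25 7-methoxy-8-{[(1-phenyl-1H-tetrazol-5-yl)sulfanyl]methyl}-2H-chromen-2-one
Conditions: 1-phenyl-1H-tetrazole-5-thiol, PPh3, DIAD, THF, 0 °C → rt
Reagents that add atoms: 1-phenyl-1H-tetrazole-5-thiol, Sc1nnnn1-c1ccccc1
Why: Mitsunobu thioetherification; the acidic thiol displaces the activated primary benzylic alcohol, and no stereocentre is involved.

Step 19
Reactants: 25 7-methoxy-8-{[(1-phenyl-1H-tetrazol-5-yl)sulfanyl]methyl}-2H-chromen-2-one
Product: 26 7-methoxy-8-{[(1-phenyl-1H-tetrazol-5-yl)sulfonyl]methyl}-2H-chromen-2-one
Conditions: (NH4)6Mo7O24·4H2O (cat.), 30% H2O2, EtOH, 0 °C → rt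
Reagents that add atoms: hydrogen peroxide, OO
Why: molybdate-catalysed peroxide oxidation of the sulfide to the sulfone; the electron-poor C3=C4 bond of the coumarin does not react with the peroxomolybdate.

Step 20
Reactants: 20 (1S,2S)-2-(7-methoxy-2-oxo-2H-chromen-6-yl)-1,4-dimethylcyclohex-3-ene-1-carbaldehyde; 26 7-methoxy-8-{[(1-phenyl-1H-tetrazol-5-yl)sulfonyl]methyl}-2H-chromen-2-one
Product: 27 7-methoxy-8-[(E)-2-[(1R,2R)-2-(7-methoxy-2-oxo-2H-chromen-6-yl)-1,4-dimethylcyclohex-3-en-1-yl]ethenyl]-2H-chromen-2-one
Conditions: KN(SiMe3)2, THF, −78 °C → rt (base added to the mixture of 20 and 26)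
Reagents that add atoms: none
Why: Julia–Kocienski olefination; the benzylic sulfonyl carbanion adds to the non-enolisable aldehyde, the alkoxide undergoes Smiles rearrangement and loses SO2 and the tetrazolone, the reversible addition of a stabilised benzylic sulfone should favour the E alkene, and the two stereocentres of the core are not involved.

## Compound list

1 | isoprene (2-methylbuta-1,3-diene) | C=CC(C)=C | starting material
2 | methacrolein (2-methylprop-2-enal) | CC(=C)C=O | starting material
3 | (S)-1,4-dimethylcyclohex-3-ene-1-carbaldehyde | C1C=C(C)CC[C@]1(C)C=O | intermediate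
4 | (S)-1,4-dimethylcyclohex-3-ene-1-carboxylic acid | C1C=C(C)CC[C@]1(C)C(=O)O | intermediate
5 | 3-methoxyphenol | COc1cccc(O)c1 | starting material
6 | (S)-1,4-dimethylcyclohex-3-ene-1-carbonyl chloride (not isolated) | C1C=C(C)CC[C@]1(C)C(=O)Cl | intermediate
7 | 3-methoxyphenyl (S)-1,4-dimethylcyclohex-3-ene-1-carboxylate | C1C=C(C)CC[C@]1(C)C(=O)Oc1cccc(OC)c1 | intermediate
8 | 3-methoxyphenyl (1S)-4-hydroxy-1,4-dimethyl-3-(phenylselanyl)cyclohexane-1-carboxylate (3,4-trans, two diastereomers) | C1C([Se]c2ccccc2)C(C)(O)CC[C@]1(C)C(=O)Oc1cccc(OC)c1 | intermediate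
9 | 3-methoxyphenyl (1S)-4-hydroxy-1,4-dimethyl-3-(phenylseleninyl)cyclohexane-1-carboxylate (not isolated) | C1C([Se](=O)c2ccccc2)C(C)(O)CC[C@]1(C)C(=O)Oc1cccc(OC)c1 | intermediate
10 | 3-methoxyphenyl (1S)-4-hydroxy-1,4-dimethylcyclohex-2-ene-1-carboxylate (both C4 epimers) | C1=CC(C)(O)CC[C@]1(C)C(=O)Oc1cccc(OC)c1 | intermediate
11 | (6aS,10aS)-3-methoxy-6a,9-dimethyl-6a,7,8,10a-tetrahydro-6H-benzo[c]chromen-6-one | COc1ccc2[C@@H]3C=C(C)CC[C@]3(C)C(=O)Oc2c1 | intermediate
12 | 2-[(1R,6S)-6-(hydroxymethyl)-3,6-dimethylcyclohex-2-en-1-yl]-5-methoxyphenol | COc1ccc([C@@H]2C=C(C)CC[C@]2(C)CO)c(O)c1 | intermediate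
13 | [(1S,2R)-2-(2,4-dimethoxyphenyl)-1,4-dimethylcyclohex-3-en-1-yl]methanol | COc1ccc([C@@H]2C=C(C)CC[C@]2(C)CO)c(OC)c1 | intermediate
14 | [(1S,2R)-2-(2,4-dimethoxyphenyl)-1,4-dimethylcyclohex-3-en-1-yl]methyl acetate | COc1ccc([C@@H]2C=C(C)CC[C@]2(C)COC(C)=O)c(OC)c1 | intermediate
15 | [(1S,2R)-2-(5-formyl-2,4-dimethoxyphenyl)-1,4-dimethylcyclohex-3-en-1-yl]methyl acetate | COc1cc(OC)c(C=O)cc1[C@@H]1C=C(C)CC[C@]1(C)COC(C)=O | intermediate
16 | [(1S,2R)-2-(5-formyl-4-hydroxy-2-methoxyphenyl)-1,4-dimethylcyclohex-3-en-1-yl]methyl acetate | COc1cc(O)c(C=O)cc1[C@@H]1C=C(C)CC[C@]1(C)COC(C)=O | intermediate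
17 | ethyl 3-[5-[(1R,6S)-6-(acetoxymethyl)-3,6-dimethylcyclohex-2-en-1-yl]-2-hydroxy-4-methoxyphenyl]prop-2-enoate (E and Z, not isolated) | CCOC(=O)C=Cc1cc([C@@H]2C=C(C)CC[C@]2(C)COC(C)=O)c(OC)cc1O | intermediate
18 | [(1S,2R)-2-(7-methoxy-2-oxo-2H-chromen-6-yl)-1,4-dimethylcyclohex-3-en-1-yl]methyl acetate | COc1cc2oc(=O)ccc2cc1[C@@H]1C=C(C)CC[C@]1(C)COC(C)=O | intermediate
19 | 6-[(1R,6S)-6-(hydroxymethyl)-3,6-dimethylcyclohex-2-en-1-yl]-7-methoxy-2H-chromen-2-one | COc1cc2oc(=O)ccc2cc1[C@@H]1C=C(C)CC[C@]1(C)CO | intermediate
20 | (1S,2S)-2-(7-methoxy-2-oxo-2H-chromen-6-yl)-1,4-dimethylcyclohex-3-ene-1-carbaldehyde | COc1cc2oc(=O)ccc2cc1[C@@H]1C=C(C)CC[C@]1(C)C=O | intermediate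
21 | umbelliferone (7-hydroxy-2H-chromen-2-one) | O=c1ccc2ccc(O)cc2o1 | starting material
22 | 7-hydroxy-2-oxo-2H-chromene-8-carbaldehyde | O=Cc1c(O)ccc2ccc(=O)oc12 | intermediate
23 | 7-methoxy-2-oxo-2H-chromene-8-carbaldehyde | COc1ccc2ccc(=O)oc2c1C=O | intermediate
24 | 8-(hydroxymethyl)-7-methoxy-2H-chromen-2-one | COc1ccc2ccc(=O)oc2c1CO | intermediate
25 | 7-methoxy-8-{[(1-phenyl-1H-tetrazol-5-yl)sulfanyl]methyl}-2H-chromen-2-one | COc1ccc2ccc(=O)oc2c1CSc1nnnn1-c1ccccc1 | intermediate
26 | 7-methoxy-8-{[(1-phenyl-1H-tetrazol-5-yl)sulfonyl]methyl}-2H-chromen-2-one | COc1ccc2ccc(=O)oc2c1CS(=O)(=O)c1nnnn1-c1ccccc1 | intermediate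
27 | 7-methoxy-8-[(E)-2-[(1R,2R)-2-(7-methoxy-2-oxo-2H-chromen-6-yl)-1,4-dimethylcyclohex-3-en-1-yl]ethenyl]-2H-chromen-2-one | COc1cc2oc(=O)ccc2cc1[C@@H]1C=C(C)CC[C@]1(C)/C=C/c1c(OC)ccc2ccc(=O)oc12 | target

## Step count and least certain steps

Total step count: 20. Longest linear sequence: 15 steps (steps 1 to 14 and step 20). The sulfone branch (steps 15 to 19) has 5 steps and joins in step 20.

**Step 6 (key step).**
- What may go wrong: the aryl ester has to leave its preferred conformation before the arene can reach C1, so ring closure may be slow. The cation could then lose a proton to a cyclohexadiene, be captured at C3 by the ester carbonyl oxygen with expulsion of the phenol, or alkylate a second molecule. Attack through the arene carbon between the two oxygens and acid-promoted migration of the product alkene to C3=C4 are further risks.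
- Fallback (sets out from 4 and 5, returns at 11): acid 4 is converted with MeI and K2CO3 into methyl (S)-1,4-dimethylcyclohex-3-ene-1-carboxylate F1. F1 is taken through the same hydroxyselenation to the hydroxy selenide F2, oxidised to the selenoxide F3 and eliminated to methyl (1S)-4-hydroxy-1,4-dimethylcyclohex-2-ene-1-carboxylate F4. F4 and free 3-methoxyphenol 5 are then coupled intermolecularly under BF3·OEt2, which is the menthadienol–resorcinol type of reaction itself. C-Alkylation ortho to the hydroxyl and para to methoxy on the face cis to the ester gives methyl (1S,2S)-2-(2-hydroxy-4-methoxyphenyl)-1,4-dimethylcyclohex-3-ene-1-carboxylate F5, whose phenol closes onto the neighbouring ester to give 11. Alkylation of so electron-rich a ring by a stabilised allyl cation is reversible, so isomers that cannot lactonise can in principle re-ionise and drain into 11. Without the tether the first bond formation is not controlled in face or position, so this is the weaker route and a reserve only.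

**Step 1.**
- What may go wrong: insufficient or opposite enantiofacial selectivity with this acyclic diene, and loss of the volatile aldehyde on isolation.
- Fallback (sets out from 1 and 2, returns at 4): an EtAlCl2-catalysed Diels–Alder reaction gives racemic 1,4-dimethylcyclohex-3-ene-1-carbaldehyde F6, and Pinnick oxidation gives the racemic acid F7. F7 is resolved by crystallisation with 1-phenylethylamine as the salt F8 (the enantiomer of the amine is chosen so that it gives the less soluble salt with the (S)-acid). Acidification liberates 4.

**Step 4.**
- What may go wrong: loss of regiocontrol in the opening of the seleniranium ion, or participation of the ester carbonyl oxygen (selenolactonisation with loss of the phenol).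
- Fallback (sets out from 7, returns at 8): epoxidation of 7 with mCPBA gives 3-methoxyphenyl (3S)-3,6-dimethyl-7-oxabicyclo[4.1.0]heptane-3-carboxylate F9. PhSeSePh and NaBH4 in EtOH then open F9 at the secondary carbon. This nucleophilic route has secure regiochemistry but exposes the aryl ester to an alkoxide medium, which is why it is second choice.

**Step 10.**
- What may go wrong: attack of the chloroiminium reagent or of adventitious HCl on the ring alkene if the formylation needs prolonged warming.
- Fallback (sets out from 13, returns at 15): bromination of 13 with NBS in MeCN at 0 °C gives [(1S,2R)-2-(5-bromo-2,4-dimethoxyphenyl)-1,4-dimethylcyclohex-3-en-1-yl]methanol F10. Treatment with n-BuLi (2.2 equiv, THF, −78 °C) and DMF gives 5-[(1R,6S)-6-(hydroxymethyl)-3,6-dimethylcyclohex-2-en-1-yl]-2,4-dimethoxybenzaldehyde F11. Acetylation of F11 gives 15.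

**Step 20.**
- What may go wrong: slow addition to the hindered neopentyl aldehyde, which gives the sulfonyl carbanion time for conjugate addition to a coumarin or for self-condensation, and erosion of E selectivity.
- Fallback (sets out from 20 and 21, returns at 27): Takai–Utimoto olefination of 20 with CrCl2, LiI and 2-(dichloromethyl)-4,4,5,5-tetramethyl-1,3,2-dioxaborolane gives 6-[(1R,6R)-3,6-dimethyl-6-[(E)-2-(4,4,5,5-tetramethyl-1,3,2-dioxaborolan-2-yl)ethenyl]cyclohex-2-en-1-yl]-7-methoxy-2H-chromen-2-one F12. Umbelliferone 21 is iodinated (I2, KI, aqueous NH3) to 7-hydroxy-8-iodo-2H-chromen-2-one F13 and methylated to 8-iodo-7-methoxy-2H-chromen-2-one F14. Suzuki–Miyaura coupling of F12 with F14 (Pd(dppf)Cl2, K3PO4, dioxane/H2O) gives 27 with the alkene geometry fixed beforehand.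

## Further compounds

F1 | step 6 | methyl (S)-1,4-dimethylcyclohex-3-ene-1-carboxylate | C1C=C(C)CC[C@]1(C)C(=O)OC
F2 | step 6 | methyl (1S)-4-hydroxy-1,4-dimethyl-3-(phenylselanyl)cyclohexane-1-carboxylate | C1C([Se]c2ccccc2)C(C)(O)CC[C@]1(C)C(=O)OC
F3 | step 6 | methyl (1S)-4-hydroxy-1,4-dimethyl-3-(phenylseleninyl)cyclohexane-1-carboxylate | C1C([Se](=O)c2ccccc2)C(C)(O)CC[C@]1(C)C(=O)OC
F4 | step 6 | methyl (1S)-4-hydroxy-1,4-dimethylcyclohex-2-ene-1-carboxylate | C1=CC(C)(O)CC[C@]1(C)C(=O)OC
F5 | step 6 | methyl (1S,2S)-2-(2-hydroxy-4-methoxyphenyl)-1,4-dimethylcyclohex-3-ene-1-carboxylate | COc1ccc([C@@H]2C=C(C)CC[C@]2(C)C(=O)OC)c(O)c1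
F6 | step 1 | racemic 1,4-dimethylcyclohex-3-ene-1-carbaldehyde | CC1=CCC(C)(C=O)CC1
F7 | step 1 | racemic 1,4-dimethylcyclohex-3-ene-1-carboxylic acid | CC1=CCC(C)(CC1)C(=O)O
F8 | step 1 | 1-phenylethylammonium (S)-1,4-dimethylcyclohex-3-ene-1-carboxylate (one amine enantiomer, drawn without its configuration) | C1C=C(C)CC[C@]1(C)C(=O)[O-].CC([NH3+])c1ccccc1
F9 | step 4 | 3-methoxyphenyl (3S)-3,6-dimethyl-7-oxabicyclo[4.1.0]heptane-3-carboxylate (both epoxide diastereomers) | C1C2OC2(C)CC[C@]1(C)C(=O)Oc1cccc(OC)c1
F10 | step 10 | [(1S,2R)-2-(5-bromo-2,4-dimethoxyphenyl)-1,4-dimethylcyclohex-3-en-1-yl]methanol | COc1cc(OC)c(Br)cc1[C@@H]1C=C(C)CC[C@]1(C)CO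
F11 | step 10 | 5-[(1R,6S)-6-(hydroxymethyl)-3,6-dimethylcyclohex-2-en-1-yl]-2,4-dimethoxybenzaldehyde | COc1cc(OC)c(C=O)cc1[C@@H]1C=C(C)CC[C@]1(C)CO
F12 | step 20 | 6-[(1R,6R)-3,6-dimethyl-6-[(E)-2-(4,4,5,5-tetramethyl-1,3,2-dioxaborolan-2-yl)ethenyl]cyclohex-2-en-1-yl]-7-methoxy-2H-chromen-2-one | COc1cc2oc(=O)ccc2cc1[C@@H]1C=C(C)CC[C@]1(C)/C=C/B1OC(C)(C)C(C)(C)O1
F13 | step 20 | 7-hydroxy-8-iodo-2H-chromen-2-one | O=c1ccc2ccc(O)c(I)c2o1
F14 | step 20 | 8-iodo-7-methoxy-2H-chromen-2-one | COc1ccc2ccc(=O)oc2c1I
A1 | alternative 1 | 6-[(1R,6R)-6-[2-(2-hydroxy-6-methoxyphenyl)-2-oxoethyl]-3,6-dimethylcyclohex-2-en-1-yl]-7-methoxy-2H-chromen-2-one | COc1cc2oc(=O)ccc2cc1[C@@H]1C=C(C)CC[C@]1(C)CC(=O)c1c(O)cccc1OC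
A2 | alternative 1 | 2-[(1R,2R)-2-(7-methoxy-2-oxo-2H-chromen-6-yl)-1,4-dimethylcyclohex-3-en-1-yl]acetic acid | COc1cc2oc(=O)ccc2cc1[C@@H]1C=C(C)CC[C@]1(C)CC(=O)O
A3 | alternative 1 | 3-methoxy-2-(trimethylsilyl)phenyl trifluoromethanesulfonate | COc1cccc(OS(=O)(=O)C(F)(F)F)c1[Si](C)(C)C
A4 | alternative 2 | 2-(2,4-dimethoxyphenyl)-4-hydroxy-1,4-dimethyl-3-nitrocyclohexane-1-carbaldehyde (aryl cis to formyl) | O=C[C@@]1(C)CCC(C)(O)C([N+](=O)[O-])[C@H]1c1ccc(OC)cc1OC
A5 | alternative 2 | 2-methyl-5-oxohexanal | CC(=O)CCC(C)C=O
A6 | alternative 2 | (E)-2,4-dimethoxy-1-(2-nitroethenyl)benzene | COc1ccc(/C=C/[N+](=O)[O-])c(OC)c1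
A7 | alternative 3 | 2-[(1R,2R)-2-(2,4-dimethoxyphenyl)-1,4-dimethylcyclohex-3-en-1-yl]-4,4,5,5-tetramethyl-1,3,2-dioxaborolane | COc1ccc([C@@H]2C=C(C)CC[C@]2(C)B3OC(C)(C)C(C)(C)O3)c(OC)c1
A8 | alternative 3 | 4,4,5,5-tetramethyl-2-(4-methylcyclohexa-1,3-dien-1-yl)-1,3,2-dioxaborolane | CC1=CC=C(B2OC(C)(C)C(C)(C)O2)CC1
A9 | alternative 3 | 2,4-dimethoxyphenyl trifluoromethanesulfonate | COc1ccc(OS(=O)(=O)C(F)(F)F)c(OC)c1
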